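Ring numbering used throughout: C1 (CH bearing the side chain), C2 (bears the exocyclic C7H2), C3 (allylic CHBr), C4 (CH2), C5 (CHBr), C6 (CMe2).
Cuts: C3-Br goes back to the epimeric C3-OH. C1-C6 and C5-Br are then cut in one operation, which opens the only ring to an acyclic 1,5-diene. The chain is cut at C2-C3 (alkenyllithium + Weinreb amide), C2-C7 (Negishi) and C1=C2 (dibromo-olefination).
Enabling feature: the array Br-C5-C6(Me2)-C1-C2(=C7H2) of the cyclohexane has a bromine vicinal to the gem-dimethyl carbon and an exocyclic methylene beta to the C6-C1 bond. This is the retron of a bromonium-initiated, allylsilane-terminated cation-olefin cyclisation.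
Forward: (S)-linalool gives C1 and the whole side chain, CBr4 gives C2, Me3SiCH2 gives C7, and 4-methylpent-3-enoic acid gives C3-C6 with both methyl groups. The chain is joined in this order and the six-membered ring is closed last, two steps before the end.
Stereochemistry: the carbinol centre comes from (S)-linalool and C3 from a CBS reduction. C1 and C5 are relayed from C3 and the alkene geometry (side chain cis to C3) in one chair transition state, and C3 is inverted at the end when OH is exchanged for Br.

Key step: step 9

Assumption: (S)-(+)-linalool (coriandrol) is taken as a commercial chiral-pool terpene of high enantiomeric purity; locants of the acyclic compounds count from the vinyl end.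

Step 1
Reactants: 1 (S)-(+)-linalool, (3S)-3,7-dimethylocta-1,6-dien-3-ol
Product: 2 (3S)-3,7-dimethyl-3-(triethylsilyloxy)octa-1,6-diene
Conditions: TESOTf, 2,6-lutidine, CH2Cl2, -78 to 0 °C
Reagents that add atoms: triethylsilyl trifluoromethanesulfonate, CC[Si](CC)(CC)OS(=O)(=O)C(F)(F)F
Why: Silyl triflate silylation of a hindered tertiary alcohol; the carbinol centre is not touched and the ether keeps this oxygen from capturing Br+ or a cation later.

Step 2
Reactants: 2 (3S)-3,7-dimethyl-3-(triethylsilyloxy)octa-1,6-diene
Product: 4 (4S)-4-methyl-4-(triethylsilyloxy)hex-5-enal, via secondary ozonide 3 (not isolated)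
Conditions: O3 (dosed to the end point of Sudan Red 7B), CH2Cl2, -78 °C; then Me2S, -78 °C to rt
Reagents that add atoms: ozone, O=[O+][O-]
Why: Chemoselective ozonolysis with reductive work-up: ozone attacks the electron-rich trisubstituted alkene far faster than the monosubstituted vinyl group next to the C-O bond, the dye end point limits the dose, and the carbinol centre is not touched.

Step 3
Reactants: 4 (4S)-4-methyl-4-(triethylsilyloxy)hex-5-enal
Product: 5 (3S)-7,7-dibromo-3-methyl-3-(triethylsilyloxy)hepta-1,6-diene
Conditions: CBr4, PPh3, Zn dust, CH2Cl2, rt (ylide formation); then 4, 0 °C to rt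
Reagents that add atoms: carbon tetrabromide, BrC(Br)(Br)Br
Why: Ramirez dibromo-olefination (first stage of the Corey-Fuchs sequence) of an unhindered aldehyde; the zinc variant forms the ylide without Ph3PBr2, so the TES ether and the vinyl group stay intact.

Step 4
Reactants: 5 (3S)-7,7-dibromo-3-methyl-3-(triethylsilyloxy)hepta-1,6-diene
Product: 6 (3S,6Z)-7-bromo-3-methyl-3-(triethylsilyloxy)-8-(trimethylsilyl)octa-1,6-diene
Conditions: Me3SiCH2MgCl, ZnCl2, THF, 0 °C; then 5, PdCl2(DPEphos) (cat.; DPEphos = bis(2-diphenylphosphinophenyl) ether), THF, 0 °C to rt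
Reagents that add atoms: (trimethylsilyl)methylmagnesium chloride, C[Si](C)(C)C[Mg]Cl
Why: trans-Selective Negishi mono-coupling of a 1,1-dibromoalkene: zerovalent palladium inserts into the less hindered C-Br bond trans to the alkyl chain, so CH2SiMe3 enters trans to the chain and the remaining bromine stands cis to it (6Z), which fixes the alkene geometry that later sets C1.

Step 5
Reactants: 7 4-methylpent-3-enoic acid
Product: 8 N-methoxy-N,4-dimethylpent-3-enamide
Conditions: MeNH(OMe)·HCl, EDC·HCl, N-methylmorpholine, CH2Cl2, 0 °C to rt
Reagents that add atoms: N,O-dimethylhydroxylamine hydrochloride, CNOC.Cl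
Why: Carbodiimide-mediated amidation to a Weinreb amide under almost neutral conditions, which leave the beta,gamma-double bond where it is.

Step 6
Reactants: 6 (3S,6Z)-7-bromo-3-methyl-3-(triethylsilyloxy)-8-(trimethylsilyl)octa-1,6-diene; 8 N-methoxy-N,4-dimethylpent-3-enamide
Product: 10 (3S,6E)-3,11-dimethyl-3-(triethylsilyloxy)-7-[(trimethylsilyl)methyl]dodeca-1,6,10-trien-8-one (side chain cis to the carbonyl group), via alkenyllithium 9 (not isolated)
Conditions: t-BuLi (2 equiv), Et2O, -78 °C; then 8, -78 °C; AcOH/Et2O quench at -78 °C
Reagents that add atoms: none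
Why: Bromine-lithium exchange with retention of the alkene geometry followed by a Weinreb ketone synthesis, in which the chelated adduct prevents over-addition and the cold acidic quench keeps the skipped enone from moving into conjugation.

Step 7
Reactants: 10 (3S,6E)-3,11-dimethyl-3-(triethylsilyloxy)-7-[(trimethylsilyl)methyl]dodeca-1,6,10-trien-8-one
Product: 11 (3S,6E,8S)-3,11-dimethyl-3-(triethylsilyloxy)-7-[(trimethylsilyl)methyl]dodeca-1,6,10-trien-8-ol
Conditions: (R)-2-methyl-CBS-oxazaborolidine (cat.), catecholborane, toluene, -78 °C; aq. NaHCO3 work-up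
Reagents that add atoms: none
Why: Corey-Bakshi-Shibata reduction: the branched alkenyl group acts as the large and the CH2 group as the small ketone substituent, so the (R)-catalyst should deliver hydride to the face that gives the (8S)-alcohol (ring C3), and catecholborane at low temperature does not hydroborate the alkenes.

Step 8
Reactants: 11 (3S,6E,8S)-3,11-dimethyl-3-(triethylsilyloxy)-7-[(trimethylsilyl)methyl]dodeca-1,6,10-trien-8-ol
Product: 12 (3S,6E,8S)-8-(tert-butyldimethylsilyloxy)-3,11-dimethyl-3-(triethylsilyloxy)-7-[(trimethylsilyl)methyl]dodeca-1,6,10-triene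
Conditions: TBSOTf, 2,6-lutidine, CH2Cl2, -78 to 0 °C
Reagents that add atoms: tert-butyldimethylsilyl trifluoromethanesulfonate, CC(C)(C)[Si](C)(C)OS(=O)(=O)C(F)(F)F
Why: Silyl triflate silylation of a hindered secondary allylic alcohol; the bulky OTBS group blocks oxygen participation and serves as the equatorial anchor in step 9, and the buffered medium spares the allylsilane.

Step 9
Reactants: 12 (3S,6E,8S)-8-(tert-butyldimethylsilyloxy)-3,11-dimethyl-3-(triethylsilyloxy)-7-[(trimethylsilyl)methyl]dodeca-1,6,10-triene
Product: 15 bromocyclohexane bis-silyl ether: ring C1 (R) bears the (3S)-3-methyl-3-(triethylsilyloxy)pent-4-enyl chain, C2 bears =CH2, C3 (S) bears OTBS, C5 (R) bears Br, C6 bears two methyl groups; C3-O and C5-Br are cis to each other and trans to the chain, via bromonium ion pair 13 (not isolated), via beta-silyl cation 14 (not isolated)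
Conditions: 2,4,4,6-tetrabromocyclohexa-2,5-dienone (TBCO, slow addition), MeNO2/CH2Cl2, -40 to -10 °C; aq. Na2S2O3/NaHCO3 work-up
Reagents that add atoms: 2,4,4,6-tetrabromocyclohexa-2,5-dienone, O=C1C(Br)=CC(Br)(Br)C=C1Br
Why: Proposed new method: TBCO hands Br+ to the terminal C5=C6 bond, the bromonium ion 13 is opened at the tertiary C6, anti to bromine, by C1 of the allylsilane, and the beta-silyl cation 14 gives its Me3Si group to the tribromophenoxide, so that C2=C7H2 is the only alkene that can form. The closest known reaction types are the bromonium-induced polyene cyclisation with bromodienone or bromosulfonium reagents (ended by proton loss) and the allylsilane-terminated cyclisation of epoxides and acetals; their merger on a substrate that holds a free allylsilane has not been shown. The single ring closes in a 6-endo mode at both partners (C5 and C6 of the bromonium ion and C1 and C2 of the alkene all become ring atoms) through a chair. C5: anti opening places Br equatorial; C1: the side chain stands cis to C3 on the alkene and therefore becomes axial, trans to C5-Br; the pair of faces is chosen by (S)-C3, whose OTBS group must lie equatorial because an axial OTBS would be syn-pentane to the axial chain, which puts C3-O cis to C5-Br and trans to the chain. The step needs Br+ to go to C5=C6 and not to the allylsilane: the inner alkene is flanked by CH2SiMe3, the branched C3 and the chain and is drained by the allylic C-O bond, the bulky dienone prefers the open isopropylidene end, and the 1,5-placed allylsilane assists Br+ transfer to C5=C6 in a concerted, nucleophile-assisted way, which also makes the ring-closing transition state the one that fixes the C5 face. The vinyl group is monosubstituted and next to a C-O bond, and both oxygens are silylated so that neither can capture 13 or 14.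

Step 10
Reactants: 15 bromocyclohexane bis-silyl ether
Product: 16 bromo diol: as 15 with free (3S)-tertiary carbinol in the chain and free ring C3 (S)-OH; ring C1 (R), C5 (R)
Conditions: HF·pyridine, pyridine, THF, 0 °C to rt
Reagents that add atoms: none
Why: Fluoride-driven cleavage of both silyl ethers with buffered HF·pyridine, a medium that is neither basic enough to eliminate the hindered secondary bromide nor acidic enough to ionise the allylic alcohols, so no stereocentre is touched.

Step 11
Reactants: 16 bromo diol
Product: 18 (3S)-5-[(1S,3R,5R)-3,5-dibromo-2,2-dimethyl-6-methylidenecyclohexyl]-3-methylpent-1-en-3-ol (target), via alkoxyphosphonium bromide 17 (not isolated)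
Conditions: CBr4, PPh3, 2,6-lutidine (buffer), CH2Cl2, -30 to 0 °C
Reagents that add atoms: carbon tetrabromide, BrC(Br)(Br)Br
Why: Appel reaction: the secondary allylic alcohol forms the alkoxyphosphonium salt 17 and is displaced by bromide in an SN2 process with inversion, ring C3 (S)-OH to (R)-Br, while the tertiary alcohol is too hindered to be activated, and low temperature in a non-polar solvent holds back SN2' attack at C7. The descriptor of ring C1 changes from R to S by priority only.

Compound list
1 | (S)-(+)-linalool | C=C[C@@](C)(O)CCC=C(C)C | starting material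
2 | (3S)-3,7-dimethyl-3-(triethylsilyloxy)octa-1,6-diene | C=C[C@@](C)(O[Si](CC)(CC)CC)CCC=C(C)C | intermediate
3 | secondary ozonide of 2 (3,3-dimethyl-1,2,4-trioxolane bearing the chain at C5, not isolated) | C=C[C@@](C)(O[Si](CC)(CC)CC)CCC1OOC(C)(C)O1 | intermediate
4 | (4S)-4-methyl-4-(triethylsilyloxy)hex-5-enal | C=C[C@@](C)(O[Si](CC)(CC)CC)CCC=O | intermediate
5 | (3S)-7,7-dibromo-3-methyl-3-(triethylsilyloxy)hepta-1,6-diene | C=C[C@@](C)(O[Si](CC)(CC)CC)CCC=C(Br)Br | intermediate
6 | (3S,6Z)-7-bromo-3-methyl-3-(triethylsilyloxy)-8-(trimethylsilyl)octa-1,6-diene | C=C[C@@](C)(O[Si](CC)(CC)CC)CC/C=C(Br)/C[Si](C)(C)C | intermediate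
7 | 4-methylpent-3-enoic acid | CC(C)=CCC(=O)O | starting material
8 | N-methoxy-N,4-dimethylpent-3-enamide | CC(C)=CCC(=O)N(C)OC | intermediate
9 | alkenyllithium from 6 (Li cis to the chain, not isolated) | C=C[C@@](C)(O[Si](CC)(CC)CC)CC/C=C([Li])/C[Si](C)(C)C | intermediate
10 | (3S,6E)-3,11-dimethyl-3-(triethylsilyloxy)-7-[(trimethylsilyl)methyl]dodeca-1,6,10-trien-8-one | C=C[C@@](C)(O[Si](CC)(CC)CC)CC/C=C(/C[Si](C)(C)C)C(=O)CC=C(C)C | intermediate
11 | (3S,6E,8S)-3,11-dimethyl-3-(triethylsilyloxy)-7-[(trimethylsilyl)methyl]dodeca-1,6,10-trien-8-ol | C=C[C@@](C)(O[Si](CC)(CC)CC)CC/C=C(/C[Si](C)(C)C)[C@@H](O)CC=C(C)C | intermediate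
12 | 8-O-TBS ether of 11 (cyclisation precursor) | C=C[C@@](C)(O[Si](CC)(CC)CC)CC/C=C(/C[Si](C)(C)C)[C@@H](O[Si](C)(C)C(C)(C)C)CC=C(C)C | intermediate
13 | C5,C6-bromonium ion of 12 with tribromophenoxide (not isolated) | C=C[C@@](C)(O[Si](CC)(CC)CC)CC/C=C(/C[Si](C)(C)C)[C@@H](O[Si](C)(C)C(C)(C)C)C[C@H]1[Br+]C1(C)C.[O-]c1c(Br)cc(Br)cc1Br | intermediate
14 | cyclised C2 cation beta to silicon with tribromophenoxide (not isolated) | C=C[C@@](C)(O[Si](CC)(CC)CC)CC[C@@H]1[C+](C[Si](C)(C)C)[C@@H](O[Si](C)(C)C(C)(C)C)C[C@@H](Br)C1(C)C.[O-]c1c(Br)cc(Br)cc1Br | intermediate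
15 | bromocyclohexane bis-silyl ether (ring C1 R, C3 S, C5 R) | C=C[C@@](C)(O[Si](CC)(CC)CC)CC[C@@H]1C(=C)[C@@H](O[Si](C)(C)C(C)(C)C)C[C@@H](Br)C1(C)C | intermediate
16 | bromo diol (ring C1 R, C3 S, C5 R; carbinol S) | C=C[C@@](C)(O)CC[C@@H]1C(=C)[C@@H](O)C[C@@H](Br)C1(C)C | intermediate
17 | C3 alkoxy(triphenyl)phosphonium bromide of 16 (not isolated) | C=C[C@@](C)(O)CC[C@@H]1C(=C)[C@@H](O[P+](c2ccccc2)(c2ccccc2)c2ccccc2)C[C@@H](Br)C1(C)C.[Br-] | intermediate
18 | (3S)-5-[(1S,3R,5R)-3,5-dibromo-2,2-dimethyl-6-methylidenecyclohexyl]-3-methylpent-1-en-3-ol | C=C[C@@](C)(O)CC[C@@H]1C(=C)[C@H](Br)C[C@@H](Br)C1(C)C | target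

Total step count: 11. Longest linear sequence: 10 (steps 1-4 and 6-11).

Steps most likely to fail

Step 9. Three processes could spoil the step.
- Br+ may be taken up by the allylsilane itself, which is bromodesilylation without ring closure.
- Br+ transfer may be irreversible and therefore blind to C3, which gives poor face selectivity at C5.
- A 1,2-hydride shift from C3 may outrun the loss of silicon.

The fallback uses known chemistry and brings the bromine in as bromide, so that no Br+ meets the allylsilane. It sets out from 12. Shi epoxidation uses the L-sorbose-derived enantiomer of the fructose ketone and KHSO5 (as 2KHSO5·KHSO4·K2SO4). It should act at the sterically open C10=C11 bond and give the (10S)-10,11-epoxide F1. LiBr/AcOH in THF should open it at the secondary carbon with inversion to the (10R)-10-bromo-11-ol F2. (CF3CO)2O/pyridine converts this into the tertiary trifluoroacetate F3. Solvolysis in (CF3)2CHOH buffered with 2,6-di-tert-butylpyridine ionises the tertiary ester with bromine participation. This is the known stereospecific entry into bromonium polyene cyclisations. The allylsilane then closes the ring and the sequence comes back to the route at 15.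

Step 11. Three processes are the risks.
- Bromide may attack C7 (SN2' transposition to the primary allylic bromide), either directly or by later isomerisation.
- Backside approach at C3 may be slow next to the axial side chain.
- The tertiary allylic alcohol may ionise.

The fallback builds the C3-Br bond by electrophilic instead of nucleophilic bromine and sets out from 16. Ac2O/pyridine acetylates only the secondary alcohol to the C3 acetate F4. Palladium-catalysed allylic silylation (Me3SiSiMe3, Pd(dba)2, LiCl, DMF) places silicon on the less hindered C7 terminus. This gives the endocyclic C2=C3 alkene with a CH2SiMe3 group, the ring allylsilane F5. NBS in CH2Cl2 at -78 °C then effects an SE2' bromodesilylation. This can only put bromine on C3 and restore C2=C7H2, and it comes back to the route at 18. Attack is expected anti to the C-Si bond, which turns away from the C1 chain, and along the axial trajectory, that is cis to the chain.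

Step 6. The alkenyllithium may deprotonate the doubly activated CH2 of 8 instead of adding. The beta,gamma-double bond of the product may also migrate into conjugation.

The fallback avoids any C3 carbonyl compound with an acidic CH2 and sets out from 6. The alkenyllithium 9 is quenched with DMF to the enal F6. Brown allylation with (-)-B-allyldiisopinocampheylborane (Et2O, -78 °C) should give the (8S)-homoallylic alcohol F7. Cross metathesis in 2-methylbut-2-ene with the second-generation Grubbs catalyst turns the terminal allyl group into the prenyl group. The sequence comes back to the route at 11, so that steps 5-7 are bypassed.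

Further compounds
F1 | step 9 | (10S)-10,11-epoxide of 12 | C=C[C@@](C)(O[Si](CC)(CC)CC)CC/C=C(/C[Si](C)(C)C)[C@@H](O[Si](C)(C)C(C)(C)C)C[C@@H]1OC1(C)C
F2 | step 9 | (10R)-10-bromo-11-ol from F1 | C=C[C@@](C)(O[Si](CC)(CC)CC)CC/C=C(/C[Si](C)(C)C)[C@@H](O[Si](C)(C)C(C)(C)C)C[C@@H](Br)C(C)(C)O
F3 | step 9 | tertiary trifluoroacetate of F2 | C=C[C@@](C)(O[Si](CC)(CC)CC)CC/C=C(/C[Si](C)(C)C)[C@@H](O[Si](C)(C)C(C)(C)C)C[C@@H](Br)C(C)(C)OC(=O)C(F)(F)F
F4 | step 11 | C3 acetate of 16 | C=C[C@@](C)(O)CC[C@@H]1C(=C)[C@@H](OC(C)=O)C[C@@H](Br)C1(C)C
F5 | step 11 | ring allylsilane (C2=C3 endocyclic, CH2SiMe3 on C2) | C=C[C@@](C)(O)CC[C@@H]1C(C[Si](C)(C)C)=CC[C@@H](Br)C1(C)C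
F6 | step 6 | (2E,6S)-6-methyl-6-(triethylsilyloxy)-2-[(trimethylsilyl)methyl]octa-2,7-dienal (chain cis to CHO) | C=C[C@@](C)(O[Si](CC)(CC)CC)CC/C=C(/C[Si](C)(C)C)C=O
F7 | step 6 | (8S)-homoallylic alcohol (terminal allyl in place of prenyl in 11) | C=C[C@@](C)(O[Si](CC)(CC)CC)CC/C=C(/C[Si](C)(C)C)[C@@H](O)CC=C
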